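0.837 is the number to carry. Call it the late share s, the target gained per starting material lost over the last stretch of a run, a local selectivity, here read from 2.00 min to 3.00 min in the green run.

| setting | green | grey | ochre | south | south-west |
|---|---|---|---|---|---|
| starting material | 1 M | 1 M | 1 M | 1.0 M | 1.0 M |
| first nucleophile | 0.80 M | 0.80 M | 0.80 M | 0.800 M | 0.800 M |
| second nucleophile | 0.76 M | 1.5 M | 2.2 M | 3.00 M | 0.800 M |
| remark | run made earlier | run made earlier | run made earlier |  |  |
| time |  |  |  | 3.0 min | 6.0 min |

| run | time / min | target / % | starting material / % |
|---|---|---|---|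
| green | 0.667 | 10.3 | 69.1 |
| green | 1.33 | 20.0 | 47.1 |
| green | 2.00 | 31.1 | 32.8 |
| green | 2.50 | 37.7 | 24.6 |
| green | 3.00 | 43.4 | 18.1 |
| grey | 0.667 | 7.2 | 68.6 |
| grey | 1.33 | 16.6 | 47.1 |
| grey | 2.00 | 25.5 | 32.2 |
| grey | 2.50 | 30.7 | 24.5 |
| grey | 3.00 | 36.5 | 18.3 |
| ochre | 0.250 | 3.2 | 87.1 |
| ochre | 0.833 | 8.2 | 63.0 |
| ochre | 1.33 | 14.5 | 48.1 |
| ochre | 2.00 | 23.8 | 32.6 |
| ochre | 3.00 | 33.3 | 18.2 |

(standard deviation of a reading: 0.5 percentage points)

- the numbers in the tables scatter by 0.5 percentage points (one standard deviation)

- the winner by amount of target, in percent of the starting material charged; "neither" if no more than 2 percentage points parts them (south / south-west / neither)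
- how much target is there at the end, in percent of the starting material charged: south
- how much target is there at the end, in percent of the starting material charged: south-west

Watch the green run in slow motion. By 0.667 min it has lost 30.9% of its starting material and shows 10.3% target, a share of 0.333. From there to 2.00 min the share reads 0.573, and at the end s. Now look at the starting material: at 3.00 min the green, grey and ochre runs hold 18.1%, 18.3% and 18.2%, though they were charged with 0.76 M, 1.5 M and 2.2 M of second nucleophile. Read a first-order constant k, the fractional loss per minute, from the green run: 0.570 min⁻¹.

Take south-west as the green run continued, its 0.800 M of second nucleophile lying close to green's 0.76 M. At 6.0 min, k leaves 3.28% of the starting material. One round with the whole-run share gives 51.3% target. Go round again: put s on what is lost after 3.00 min, and get 55.8%.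

For south, follow target at 3.00 min through the green, grey and ochre runs: 43.4%, 36.5%, 33.3%, the second step about half the first. Halve it again: 31.7%. So I expect south-west ahead.

The forecast names south-west, with 31.5% for south and 62% for south-west, and it reasons that “Target per starting material lost rises with time”. Its south-west figure stands higher than my 55.8%; for south the two of us lie close.

South-west gives 57.0% and south 31.9%, so south-west wins.

    first nucleophile ⇌ dormant form (K = 3.92, k = 0.191 s⁻¹)
    2 second nucleophile → homo dimer (k = 0.0215 M⁻¹ s⁻¹)
    starting material → intermediate (k = 0.00939 s⁻¹)
    first nucleophile + intermediate → target (k = 24.2 M⁻¹ s⁻¹)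
    second nucleophile + intermediate → other capture product (k = 24.6 M⁻¹ s⁻¹)

In south-west, 0.050% of the charged second nucleophile stands unbound at 6.00 min. Now put s on south: at 3.00 min it still holds 18.4% starting material, so s on that rest reckons 47.3% target, and south left until 30.0 min holds 48.7%.

The data come from a simulation on assumed constants, and the scatter is random.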